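**Plan**

- Retrosynthesis: after removal of the tiglate (ester C–O), the two aryl acetals and the quinone oxidation level, the naphthalene is cut at C3–C4, C1–C2 and C1–C8a into an aryl(methoxy)carbene chromium complex, a terminal alkyne and one CO ligand.
- Enabling feature: ring A (C1–C4 with C4a/C8a) carries oxygen at C1 and C4 in a para relationship, one carbon substituent at C2 and hydrogen at C3. It is fused to ring B (C5–C8), whose oxygens at C5 and C8 leave a single free ortho C–H beside the carbene-bearing carbon.
- Forward order: ring B is hydroquinone (bis-MOM ether, ortho-lithiation, Cr(CO)6, O-methylation). Ring A is closed in one operation by carbene/alkyne/CO benzannulation. Oxidation to the quinone, desilylation, esterification with tiglic acid and acetal cleavage finish the molecule.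
- Stereochemistry: the single (S) stereocentre is taken from methyl (S)-glycidate, opened at its CH2 terminus by an isobutenyl copper reagent, so no isomerisation-prone β,γ-unsaturated aldehyde is needed. The centre is a spectator from then on, and the E olefin of the ester is that of tiglic acid.

Key step: step 7

Remark: the target is a naphthazarin whose 1,4-dione/5,8-diol and 5,8-dione/1,4-diol forms interconvert by proton shift; the route is written for the tautomer drawn, with the (S) carbinol of the alkannin series.

**Route**

Step 1
Reactants: 1 hydroquinone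
Product: 2 1,4-bis(methoxymethoxy)benzene
Conditions: NaH, MOMCl, DMF, 0 °C → rt
Reagents that add atoms: chloromethyl methyl ether (MOMCl), COCCl
Why: Williamson etherification of both phenoxides with the reactive α-chloro ether is routine and installs acetals that later direct lithiation and come off under mild acid.

Step 2
Reactants: 2 1,4-bis(methoxymethoxy)benzene; 3 Cr(CO)6 (chromium hexacarbonyl)
Product: 6 pentacarbonyl{[2,5-bis(methoxymethoxy)phenyl](methoxy)methylidene}chromium, via aryllithium 4 (not isolated), via lithium acylchromate 5 (not isolated)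
Conditions: n-BuLi, THF, 0 °C → rt; Cr(CO)6, 0 °C → rt; then Me3OBF4, CH2Cl2, 0 °C
Reagents that add atoms: trimethyloxonium tetrafluoroborate (Me3OBF4), C[O+](C)C.F[B-](F)(F)F
Why: Acetal-directed ortho-lithiation (all four ring C–H positions of 2 are equivalent), addition of the aryllithium to a CO ligand and O-methylation of the acylchromate constitute the classical Fischer carbene synthesis.

Step 3
Reactants: 7 methyl (S)-glycidate; 8 2-methylprop-1-enylmagnesium bromide
Product: 9 methyl (S)-2-hydroxy-5-methylhex-4-enoate
Conditions: CuI (10 mol%), THF, −78 → −40 °C; then aq. NH4Cl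
Reagents that add atoms: none
Why: Copper-catalysed SN2 opening of the epoxide by the alkenyl Grignard reagent occurs at the unsubstituted CH2 faster than addition to the ester at low temperature, so the glycidate stereocentre is carried over unchanged as the (S)-α-hydroxy ester.

Step 4
Reactants: 9 methyl (S)-2-hydroxy-5-methylhex-4-enoate
Product: 10 methyl (S)-2-(tert-butyldimethylsilyloxy)-5-methylhex-4-enoate
Conditions: TBSCl, imidazole, DMF, rt
Reagents that add atoms: tert-butyldimethylsilyl chloride (TBSCl), CC(C)(C)[Si](C)(C)Cl
Why: Standard silylation of a secondary alcohol, needed because a free propargylic hydroxyl would trap the ketene intermediate of the later benzannulation.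

Step 5
Reactants: 10 methyl (S)-2-(tert-butyldimethylsilyloxy)-5-methylhex-4-enoate
Product: 11 (S)-2-(tert-butyldimethylsilyloxy)-5-methylhex-4-enal
Conditions: i-Bu2AlH (1.1 equiv), CH2Cl2, −78 °C; then aq. KNaC4H4O6
Reagents that add atoms: none
Why: Partial reduction of an α-silyloxy methyl ester with one equivalent of i-Bu2AlH at −78 °C stops at the aldehyde because the chelated tetrahedral aluminate survives until work-up.

Step 6
Reactants: 11 (S)-2-(tert-butyldimethylsilyloxy)-5-methylhex-4-enal
Product: 12 (S)-tert-butyldimethyl[(6-methylhept-5-en-1-yn-3-yl)oxy]silane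
Conditions: dimethyl (1-diazo-2-oxopropyl)phosphonate, K2CO3, MeOH, 0 °C → rt
Reagents that add atoms: dimethyl (1-diazo-2-oxopropyl)phosphonate (Ohira–Bestmann reagent), CC(=O)C(=[N+]=[N-])P(=O)(OC)OC
Why: Seyferth–Gilbert homologation with the Ohira–Bestmann reagent converts the aldehyde into the terminal alkyne under mild carbonate conditions that α-silyloxy aldehydes generally tolerate without loss of configuration.

Step 7
Reactants: 6 pentacarbonyl{[2,5-bis(methoxymethoxy)phenyl](methoxy)methylidene}chromium; 12 (S)-tert-butyldimethyl[(6-methylhept-5-en-1-yn-3-yl)oxy]silane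
Product: 14 (S)-2-[1-(tert-butyldimethylsilyloxy)-4-methylpent-3-enyl]-4-methoxy-5,8-bis(methoxymethoxy)naphthalen-1-ol, via tricarbonylchromium naphthol complex 13 (not isolated)
Conditions: 12 (1.5–2 equiv), degassed THF, 55 °C, Ar; then air, Et2O, rt
Reagents that add atoms: none
Why: Dötz benzannulation: thermal loss of one CO from 6, assisted by the neighbouring acetal oxygen, opens a site for alkyne 12, which inserts into the Cr=C bond with its unsubstituted carbon bonded to the carbene carbon (C3–C4), and CO insertion then gives a chromium-bound vinylketene (C1–C2). Ring A closes by 6π electrocyclisation of this aryl vinylketene onto the only free ortho carbon of the aryl group (C1–C8a), and tautomerisation of the cyclohexadienone gives the naphthol as its Cr(CO)3 complex 13, which air releases as 14. The closest precedent is the benzannulation of (ortho-alkoxyaryl)(methoxy)carbene chromium complexes with terminal alkynes, which gives 4-methoxy-1-naphthols with the alkyne substituent next to the hydroxyl. No stereocentre is formed: the propargylic centre of 12 is not a reacting atom, and the planar chirality of 13 disappears on decomplexation. The step needs chemoselectivity for the CO-inserted phenol over indene, furan or cyclobutenone products, which the methoxy carbene, the donor solvent, the moderate temperature and the excess of alkyne should secure, and a single closure site, which the 2,5-disubstituted aryl group guarantees. Insertion regiochemistry is steered by the terminal alkyne, and even the minor orientation would end in the same naphthazarin because C2 and C3 become equivalent once both peri acetals are removed.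

Step 8
Reactants: 14 (S)-2-[1-(tert-butyldimethylsilyloxy)-4-methylpent-3-enyl]-4-methoxy-5,8-bis(methoxymethoxy)naphthalen-1-ol
Product: 15 (S)-2-[1-(tert-butyldimethylsilyloxy)-4-methylpent-3-enyl]-5,8-bis(methoxymethoxy)naphthalene-1,4-dione
Conditions: PhI(OAc)2, MeCN/H2O, 0 °C
Reagents that add atoms: water, O
Why: Oxidative demethylation of a para-methoxy phenol by a trivalent iodine reagent, in which the free C1 hydroxyl binds iodine, water adds at C4 and methanol is lost, so only ring A becomes the quinone while the acetal-protected ring, the silyl ether and the olefin are left alone.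

Step 9
Reactants: 15 (S)-2-[1-(tert-butyldimethylsilyloxy)-4-methylpent-3-enyl]-5,8-bis(methoxymethoxy)naphthalene-1,4-dione
Product: 16 (S)-2-(1-hydroxy-4-methylpent-3-enyl)-5,8-bis(methoxymethoxy)naphthalene-1,4-dione
Conditions: HF·pyridine, pyridine, THF, 0 °C → rt
Reagents that add atoms: none
Why: Fluoride-mediated cleavage of the secondary silyl ether under buffered, weakly acidic conditions avoids the basic media that quinones tolerate poorly and should leave the aryl acetals in place.

Step 10
Reactants: 16 (S)-2-(1-hydroxy-4-methylpent-3-enyl)-5,8-bis(methoxymethoxy)naphthalene-1,4-dione; 17 tiglic acid, (E)-2-methylbut-2-enoic acid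
Product: 18 (S)-1-[5,8-bis(methoxymethoxy)-1,4-dioxo-1,4-dihydronaphthalen-2-yl]-4-methylpent-3-enyl (E)-2-methylbut-2-enoate
Conditions: DCC, DMAP (cat.), CH2Cl2, 0 °C → rt
Reagents that add atoms: none
Why: Steglich esterification (carbodiimide activation with DMAP acyl transfer) acylates the secondary alcohol with retention at carbon, and the E-configured tiglate is the thermodynamically preferred isomer, so its geometry is not at risk.

Step 11
Reactants: 18 (S)-1-[5,8-bis(methoxymethoxy)-1,4-dioxo-1,4-dihydronaphthalen-2-yl]-4-methylpent-3-enyl (E)-2-methylbut-2-enoate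
Product: 19 (S)-1-(5,8-dihydroxy-1,4-dioxo-1,4-dihydronaphthalen-2-yl)-4-methylpent-3-enyl (E)-2-methylbut-2-enoate
Conditions: CF3CO2H, CH2Cl2 (trace H2O), 0 °C; then aq. NaHCO3
Reagents that add atoms: none
Why: Acid-catalysed acetal hydrolysis is especially easy for aryl methoxymethyl ethers peri to a quinone carbonyl, because the released phenols are held in hydrogen bonds, so brief exposure to dilute acid at 0 °C should spare the allylic ester and the trisubstituted olefin.

**Compound list**

1 | hydroquinone | Oc1ccc(O)cc1 | starting material
2 | 1,4-bis(methoxymethoxy)benzene | COCOc1ccc(OCOC)cc1 | intermediate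
3 | Cr(CO)6, chromium hexacarbonyl | O=C=[Cr](=C=O)(=C=O)(=C=O)(=C=O)=C=O | starting material
4 | [2,5-bis(methoxymethoxy)phenyl]lithium | [Li]c1cc(OCOC)ccc1OCOC | intermediate (not isolated)
5 | lithium pentacarbonyl[2,5-bis(methoxymethoxy)benzoyl]chromate | [Li+].[O-]C(=[Cr](=C=O)(=C=O)(=C=O)(=C=O)=C=O)c1cc(OCOC)ccc1OCOC | intermediate (not isolated)
6 | pentacarbonyl{[2,5-bis(methoxymethoxy)phenyl](methoxy)methylidene}chromium | COCOc1ccc(OCOC)c(c1)C(OC)=[Cr](=C=O)(=C=O)(=C=O)(=C=O)=C=O | intermediate
7 | methyl (S)-glycidate, methyl (2S)-oxirane-2-carboxylate | COC(=O)[C@@H]1CO1 | starting material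
8 | 2-methylprop-1-enylmagnesium bromide | CC(C)=C[Mg]Br | starting material
9 | methyl (S)-2-hydroxy-5-methylhex-4-enoate | COC(=O)[C@@H](O)CC=C(C)C | intermediate
10 | methyl (S)-2-(tert-butyldimethylsilyloxy)-5-methylhex-4-enoate | COC(=O)[C@@H](O[Si](C)(C)C(C)(C)C)CC=C(C)C | intermediate
11 | (S)-2-(tert-butyldimethylsilyloxy)-5-methylhex-4-enal | O=C[C@@H](O[Si](C)(C)C(C)(C)C)CC=C(C)C | intermediate
12 | (S)-tert-butyldimethyl[(6-methylhept-5-en-1-yn-3-yl)oxy]silane | C#C[C@@H](O[Si](C)(C)C(C)(C)C)CC=C(C)C | intermediate
13 | tricarbonyl(η6-naphthol 14)chromium, Cr(CO)3 π-bound to ring A (SMILES written as the naphthol plus the Cr(CO)3 fragment) | COc1cc([C@@H](O[Si](C)(C)C(C)(C)C)CC=C(C)C)c(O)c2c(OCOC)ccc(OCOC)c12.O=C=[Cr](=C=O)=C=O | intermediate (not isolated)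
14 | (S)-2-[1-(tert-butyldimethylsilyloxy)-4-methylpent-3-enyl]-4-methoxy-5,8-bis(methoxymethoxy)naphthalen-1-ol | COc1cc([C@@H](O[Si](C)(C)C(C)(C)C)CC=C(C)C)c(O)c2c(OCOC)ccc(OCOC)c12 | intermediate
15 | (S)-2-[1-(tert-butyldimethylsilyloxy)-4-methylpent-3-enyl]-5,8-bis(methoxymethoxy)naphthalene-1,4-dione | CC(C)(C)[Si](C)(C)O[C@@H](CC=C(C)C)C1=CC(=O)c2c(OCOC)ccc(OCOC)c2C1=O | intermediate
16 | (S)-2-(1-hydroxy-4-methylpent-3-enyl)-5,8-bis(methoxymethoxy)naphthalene-1,4-dione | O[C@@H](CC=C(C)C)C1=CC(=O)c2c(OCOC)ccc(OCOC)c2C1=O | intermediate
17 | tiglic acid, (E)-2-methylbut-2-enoic acid | C/C=C(\C)C(=O)O | starting material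
18 | (S)-1-[5,8-bis(methoxymethoxy)-1,4-dioxo-1,4-dihydronaphthalen-2-yl]-4-methylpent-3-enyl (E)-2-methylbut-2-enoate | C/C=C(\C)C(=O)O[C@@H](CC=C(C)C)C1=CC(=O)c2c(OCOC)ccc(OCOC)c2C1=O | intermediate
19 | (S)-1-(5,8-dihydroxy-1,4-dioxo-1,4-dihydronaphthalen-2-yl)-4-methylpent-3-enyl (E)-2-methylbut-2-enoate | C/C=C(\C)C(=O)O[C@@H](CC=C(C)C)C1=CC(=O)c2c(O)ccc(O)c2C1=O | target

**Step count and risks**

Total steps: 11 (steps 1–2 carbene complex, steps 3–6 alkyne, steps 7–11 convergent end game).
Longest linear sequence: 9 steps (steps 3–11, from methyl (S)-glycidate 7).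

Steps most likely to fail:

1. Step 7. The thermal activation needed to expel CO from the pentacarbonyl complex may let carbene decomposition outrun uptake of the α-branched alkyne. The inserted vinylcarbene may also cyclise without CO (indene) or close to a cyclobutenone instead of the phenol. Fallback: set out from 6 and separate CO loss from ring formation. Warming 6 in tert-butyl methyl ether under a slow argon stream should expel one CO and give the isolable chelate in which the ortho acetal oxygen occupies the vacated site, tetracarbonyl{[2,5-bis(methoxymethoxy)phenyl](methoxy)methylidene-κC,κO}chromium F1. F1 is then combined with alkyne 12 at room temperature, where such chelates take up alkynes without further heating, and aerobic work-up brings the sequence back to the route at 14.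

2. Step 11. The acid needed for acetal cleavage may also ionise or solvolyse the tiglate at the carbinol once the electron-rich naphthazarin is unveiled, or protonate the trisubstituted olefin. Fallback: set out from 16 and reverse the order of the last two operations. Both acetals are removed first with dilute aqueous HCl in THF at 0 °C → rt, when no acyloxy leaving group is present, giving (S)-5,8-dihydroxy-2-(1-hydroxy-4-methylpent-3-enyl)naphthalene-1,4-dione (alkannin) F2. F2 is then acylated with tiglic acid 17 (DCC, DMAP, CH2Cl2) selectively at the side-chain hydroxyl, the two peri hydroxyls being locked in hydrogen bonds to the quinone carbonyls, which returns to the route at 19.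

3. Step 6. Carbonate-mediated enolisation of the α-silyloxy aldehyde before it is trapped would erode the only stereocentre. Fallback: set out from 11 and use the two-stage Corey–Fuchs sequence. CBr4/PPh3/Zn in CH2Cl2 consumes the aldehyde under non-basic conditions to give (S)-tert-butyl[(1,1-dibromo-6-methylhepta-1,5-dien-3-yl)oxy]dimethylsilane F3. n-BuLi (2 equiv, THF, −78 °C) followed by H2O then converts F3, by bromine–lithium exchange and 1,2-shift, into the alkyne, rejoining the route at 12.

**Further compounds**

F1 | step 7 | tetracarbonyl{[2,5-bis(methoxymethoxy)phenyl](methoxy)methylidene-κC,κO}chromium (ortho acetal oxygen bound to Cr) | COC[O+]1c2ccc(OCOC)cc2C(OC)=[Cr-]1(=C=O)(=C=O)(=C=O)=C=O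
F2 | step 11 | (S)-5,8-dihydroxy-2-(1-hydroxy-4-methylpent-3-enyl)naphthalene-1,4-dione (alkannin) | O[C@@H](CC=C(C)C)C1=CC(=O)c2c(O)ccc(O)c2C1=O
F3 | step 6 | (S)-tert-butyl[(1,1-dibromo-6-methylhepta-1,5-dien-3-yl)oxy]dimethylsilane | BrC(Br)=C[C@@H](O[Si](C)(C)C(C)(C)C)CC=C(C)C
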